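**Retrosynthetic overview**
1. The plan rests on C4 of the cyclohexenone. It bears two alkenyl carbons, ring C3 and C1' of the trienamide, so it is traced back to a non-stereogenic divinyl carbinol carbon beside C5, the one ring stereocentre taken from (R)-malic acid.
2. Key disconnection C2=C3: ring-closing metathesis of an acryloyl terminus onto one of the two diastereotopic C4 vinyl groups, the choice being made by a temporary five-membered O4–Si–O5 ring (cis fusion).
3. Later disconnections: C2–N (2-iodoenone plus (R,E)-2,4-dimethyloct-2-enamide under CuI), C1'=C2' (cross-metathesis of the surviving vinyl group to the enal), C3'=C4' (Horner–Wadsworth–Emmons with the phosphonocrotonamide of 2-amino-3-hydroxycyclopent-2-enone), then desilylation.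
4. Ring order: dioxolanone (temporary) → dioxasilolane (tether) → cyclohexenone (metathesis); the cyclopentenone ring is bought as cyclopentane-1,3-dione.

Key step: step 5

Remark: the cyclohexenone is numbered C1 (ketone), C2 (N-bearing), C3, C4 (tertiary carbinol), C5 (secondary carbinol), C6, and the trienamide C1' to C7' outward from C4; (R)-malic acid, the unnatural enantiomer, is assumed to be purchased.

**Main line to the iodoenone**

Step 1
Reactants: 1 (R)-malic acid
Product: 2 (R)-2-(2,2-dimethyl-5-oxo-1,3-dioxolan-4-yl)acetic acid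
Conditions: Me2C(OMe)2, TsOH·H2O (cat.), rt
Reagents that add atoms: 2,2-dimethoxypropane, COC(C)(C)OC
Why: Acid-catalysed acetal exchange closes the five-membered 1,3-dioxolan-4-one on the α-hydroxy acid unit in preference to a six-membered ring on the β-carboxyl, which stays free; the malate stereocentre is not touched.

Step 2
Reactants: 2 (R)-2-(2,2-dimethyl-5-oxo-1,3-dioxolan-4-yl)acetic acid
Product: 4 (R)-2-(2,2-dimethyl-5-oxo-1,3-dioxolan-4-yl)-N-methoxy-N-methylacetamide, via acid chloride 3 (not isolated)
Conditions: (COCl)2, DMF (cat.), CH2Cl2, 0 °C to rt; concentrate; then MeNHOMe·HCl, pyridine, CH2Cl2, 0 °C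
Reagents that add atoms: N,O-dimethylhydroxylamine hydrochloride, CNOC.Cl; oxalyl chloride, ClC(=O)C(=O)Cl (chlorine of 3 only)
Why: Acyl chloride formation and N-acylation (Weinreb amide synthesis) should outpace aminolysis of the dioxolanone at 0 °C with one equivalent of the hydroxylamine.

Step 3
Reactants: 4 (R)-2-(2,2-dimethyl-5-oxo-1,3-dioxolan-4-yl)-N-methoxy-N-methylacetamide; 5 vinylmagnesium bromide
Product: 6 (5R)-6-ethenyl-5,6-dihydroxyocta-1,7-dien-3-one
Conditions: 5 (6 equiv), THF, 4 added to the reagent at −20 °C, then 0 °C; poured into cold 1 M HCl; used crude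
Reagents that add atoms: none
Why: Grignard addition in which the dioxolanone reacts as an activated ester and takes two vinyl groups at C4 (the expelled acetone consumes a further equivalent), while the N-methoxy-N-methylamide stops at its magnesium chelate and releases the vinyl ketone only on quench (Weinreb ketone synthesis); the excess of reagent keeps the C4 alkoxide from lactonising onto the amide, the acidic quench keeps the freed hydroxylamine from adding to the enone, and carbonyl addition should be faster than enolisation so that C5 keeps its configuration.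

Step 4
Reactants: 6 (5R)-6-ethenyl-5,6-dihydroxyocta-1,7-dien-3-one; 7 di-tert-butylsilyl bis(trifluoromethanesulfonate)
Product: 8 1-[(5R)-2,2-di-tert-butyl-4,4-diethenyl-1,3,2-dioxasilolan-5-yl]but-3-en-2-one
Conditions: 2,6-lutidine, CH2Cl2, 0 °C to rt
Reagents that add atoms: none
Why: Silylene formation: the bis(triflate) silylates O5 and the tethered silyl triflate then closes the five-membered dioxasilolane on the hindered tertiary O4; C4 carries two identical vinyl groups and is still not a stereocentre.

Step 5
Reactants: 8 1-[(5R)-2,2-di-tert-butyl-4,4-diethenyl-1,3,2-dioxasilolan-5-yl]but-3-en-2-one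
Product: 9 cis-fused di-tert-butylsilylene of (4S,5R)-4,5-dihydroxy-4-vinylcyclohex-2-en-1-one [(3aS,7aR)-2,2-di-tert-butyl-3a-ethenyl-3a,7a-dihydro-1,3,2-benzodioxasilol-6(7H)-one]
Conditions: second-generation Grubbs catalyst (H2IMes)(PCy3)Cl2Ru=CHPh (10 mol%), toluene (5 mM), 80 °C, argon sparge
Reagents that add atoms: none
Why: Ring-closing olefin metathesis: the ruthenium alkylidene exchanges reversibly with the terminal alkenes, a carbene on a C4 vinyl group adds to the acryloyl alkene through a metallacyclobutane, and cycloreversion with loss of ethene gives the C2=C3 bond of the enone irreversibly. The closest known reactions are enone-forming ring-closing metathesis of acryloyl dienes and diastereotopic-group-selective ring-closing metathesis of divinyl carbinols. The carbocycle closes as a six-membered ring by joining the acryloyl CH (future C2) to the inner carbon of one vinyl group (future C3), fused to the existing dioxasilolane. C4 becomes a stereocentre only in this step, and its (S) configuration is dictated by C5 (R, from malic acid): on the five-membered O–Si–O ring only the vinyl group cis to the C6 methylene can reach the acryloyl terminus and give the cis-fused bicycle, whereas the other vinyl group would have to close a trans-fused ring across the nearly eclipsed O4–C4–C5–O5 unit. The step needs group selectivity between the two vinyl groups, which the silylene tether supplies, and ring closure in preference to oligomerisation, which high dilution and the low cross-metathesis reactivity of vinyl groups on a fully substituted carbon should secure.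

Step 6
Reactants: 9 cis-fused di-tert-butylsilylene of (4S,5R)-4,5-dihydroxy-4-vinylcyclohex-2-en-1-one
Product: 10 cis-fused di-tert-butylsilylene of (4S,5R)-4,5-dihydroxy-2-iodo-4-vinylcyclohex-2-en-1-one
Conditions: I2, pyridine, CH2Cl2, 0 °C to rt
Reagents that add atoms: iodine, II
Why: Johnson α-iodination of an enone (conjugate addition of pyridine at C3, iodination of the enolate at C2 and loss of pyridine), a reaction that tolerates a fully substituted C4; the isolated vinyl group and the silylene should be inert.

**Side-chain amide**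

Step 7
Reactants: 11 (R)-4-benzyloxazolidin-2-one; 12 hexanoyl chloride
Product: 13 (R)-4-benzyl-3-hexanoyloxazolidin-2-one
Conditions: n-BuLi, THF, −78 °C; then 12, −78 °C to 0 °C
Reagents that add atoms: none
Why: N-Acylation of the lithiated oxazolidinone (loading of the Evans auxiliary).

Step 8
Reactants: 13 (R)-4-benzyl-3-hexanoyloxazolidin-2-one
Product: 14 (R)-4-benzyl-3-[(R)-2-methylhexanoyl]oxazolidin-2-one
Conditions: NaN(SiMe3)2, THF, −78 °C; then MeI, −78 °C
Reagents that add atoms: iodomethane, CI
Why: Evans asymmetric alkylation: the chelated Z sodium enolate is methylated on the face away from the benzyl group, which sets the (R) centre of the side chain.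

Step 9
Reactants: 14 (R)-4-benzyl-3-[(R)-2-methylhexanoyl]oxazolidin-2-one
Product: 15 (R)-2-methylhexan-1-ol
Conditions: LiBH4, MeOH (1 equiv), Et2O, 0 °C
Reagents that add atoms: none
Why: Reductive removal of the auxiliary with LiBH4, which attacks the exocyclic imide carbonyl and does not epimerise the α-centre.

Step 10
Reactants: 15 (R)-2-methylhexan-1-ol
Product: 17 ethyl (R,E)-2,4-dimethyloct-2-enoate, via (R)-2-methylhexanal 16 (not isolated)
Conditions: Dess–Martin periodinane, NaHCO3, CH2Cl2, 0 °C to rt; then Ph3P=C(Me)CO2Et, rt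
Reagents that add atoms: ethyl 2-(triphenylphosphoranylidene)propanoate, CCOC(=O)C(C)=P(c1ccccc1)(c1ccccc1)c1ccccc1
Why: Dess–Martin oxidation followed in the same flask by Wittig olefination with the stabilised α-methyl ylide, which should give the E trisubstituted enoate; the α-branched aldehyde is not isolated so that it cannot epimerise.

Step 11
Reactants: 17 ethyl (R,E)-2,4-dimethyloct-2-enoate
Product: 18 (R,E)-2,4-dimethyloct-2-enamide
Conditions: AlMe3, NH4Cl, toluene, 0 °C to 50 °C; aqueous HCl work-up
Reagents that add atoms: ammonium chloride, [NH4+].[Cl-]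
Why: Aminolysis of the ester with the aluminium amide made from AlMe3 and NH4Cl (Weinreb amidation), a direct route to the primary amide that leaves the hindered enoate double bond alone.

**Union and chain extension**

Step 12
Reactants: 10 cis-fused di-tert-butylsilylene of (4S,5R)-4,5-dihydroxy-2-iodo-4-vinylcyclohex-2-en-1-one; 18 (R,E)-2,4-dimethyloct-2-enamide
Product: 19 (R,E)-N-[(4S,5R)-4,5-(di-tert-butylsilanediyldioxy)-1-oxo-4-vinylcyclohex-2-en-2-yl]-2,4-dimethyloct-2-enamide (cyclohexenone numbering)
Conditions: CuI (10 mol%), MeNHCH2CH2NHMe (20 mol%), K3PO4, toluene, 60 °C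
Reagents that add atoms: none
Why: Copper-catalysed Goldberg–Buchwald amidation of the alkenyl iodide with the primary amide, with retention of the C2=C3 position; the mild insoluble base is chosen to limit E1cB loss of the C5 silyloxy group.

Step 13
Reactants: 19 (R,E)-N-[(4S,5R)-4,5-(di-tert-butylsilanediyldioxy)-1-oxo-4-vinylcyclohex-2-en-2-yl]-2,4-dimethyloct-2-enamide
Product: 20 (R,E)-N-[(4S,5R)-4,5-(di-tert-butylsilanediyldioxy)-1-oxo-4-[(E)-3-oxoprop-1-enyl]cyclohex-2-en-2-yl]-2,4-dimethyloct-2-enamide
Conditions: second-generation Hoveyda–Grubbs catalyst (H2IMes)Cl2Ru=CH(C6H4-2-OiPr) (10 mol%), crotonaldehyde (10 equiv), CH2Cl2, 40 °C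
Reagents that add atoms: (E)-crotonaldehyde, C/C=C/C=O
Why: Olefin cross-metathesis of the monosubstituted C4 vinyl group with crotonaldehyde (propene is lost), E-selective under thermodynamic control; the other alkenes are trisubstituted and conjugated and should not engage.

**Phosphonate reagent**

Step 14
Reactants: 21 cyclopentane-1,3-dione
Product: 22 3-hydroxy-2-nitrocyclopent-2-en-1-one (2-nitrocyclopentane-1,3-dione)
Conditions: HNO3 (fuming), Et2O, 0 °C to rt
Reagents that add atoms: nitric acid, O[N+](=O)[O-]
Why: Electrophilic nitration of the enolised 1,3-dione at C2.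

Step 15
Reactants: 22 3-hydroxy-2-nitrocyclopent-2-en-1-one
Product: 23 2-amino-3-hydroxycyclopent-2-en-1-one hydrochloride
Conditions: H2 (1 atm), Pd/C, HCl, MeOH, rt
Reagents that add atoms: hydrogen chloride, Cl
Why: Catalytic hydrogenation of the nitro group to the amine, trapped as its hydrochloride because the free aminodione condenses with itself.

Step 16
Reactants: 24 triethyl (E)-4-phosphonocrotonate
Product: 25 (E)-4-(diethoxyphosphoryl)but-2-enoic acid
Conditions: LiOH·H2O (1.1 equiv), THF/H2O, 0 °C; then aqueous HCl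
Reagents that add atoms: lithium hydroxide, [Li+].[OH-]
Why: Saponification of the carboxylic ester, which is far more easily hydrolysed than the phosphonate esters.

Step 17
Reactants: 25 (E)-4-(diethoxyphosphoryl)but-2-enoic acid; 23 2-amino-3-hydroxycyclopent-2-en-1-one hydrochloride
Product: 27 diethyl (E)-[4-[(2-hydroxy-5-oxocyclopent-1-en-1-yl)amino]-4-oxobut-2-en-1-yl]phosphonate, via phosphonocrotonyl chloride 26 (not isolated)
Conditions: (COCl)2, DMF (cat.), CH2Cl2, 0 °C to rt; concentrate; then 23, pyridine, DMF, 0 °C to rt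
Reagents that add atoms: oxalyl chloride, ClC(=O)C(=O)Cl (chlorine of 26 only)
Why: N-Acylation through the acid chloride; any O-acylated enol should pass to the amide by O-to-N acyl shift, and pyridine is too weak a base to form a ketene from the γ-acidic acyl chloride.

**Endgame**

Step 18
Reactants: 20 enal from step 13; 27 diethyl (E)-[4-[(2-hydroxy-5-oxocyclopent-1-en-1-yl)amino]-4-oxobut-2-en-1-yl]phosphonate
Product: 28 O4,O5-di-tert-butylsilanediyl derivative of the target: (2E,4E,6E)-7-[(4S,5R)-4,5-(di-tert-butylsilanediyldioxy)-2-[(R,E)-2,4-dimethyloct-2-enamido]-1-oxocyclohex-2-en-4-yl]-N-(2-hydroxy-5-oxocyclopent-1-en-1-yl)hepta-2,4,6-trienamide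
Conditions: 27 (3 equiv), LiN(SiMe3)2 (5.9 equiv), THF, −78 °C; then 20, −78 °C to −20 °C; AcOH quench
Reagents that add atoms: none
Why: Horner–Wadsworth–Emmons olefination with the dianion of 27 (enolate plus phosphonate carbanion), which adds 1,2 to the enal and should give the E C3'=C4' bond; the enolate charge shields the reagent N–H and the excess of reagent absorbs the acidic enamide N–H of 20.

Step 19
Reactants: 28 O4,O5-di-tert-butylsilanediyl derivative of the target
Product: 29 CNP0154433.2, (2E,4E,6E)-7-[(1S,6R)-3-[(R,E)-2,4-dimethyloct-2-enamido]-1,6-dihydroxy-4-oxocyclohex-2-en-1-yl]-N-(2-hydroxy-5-oxocyclopent-1-en-1-yl)hepta-2,4,6-trienamide [(4S,5R) in the cyclohexenone numbering used here]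
Conditions: HF·pyridine, pyridine, THF, 0 °C
Reagents that add atoms: none
Why: Fluoride-assisted cleavage of both Si–O bonds (desilylation), buffered with pyridine so that the tertiary, doubly allylic C4 carbinol is not ionised.

**Compound list**

1 | (R)-malic acid | OC(=O)[C@H](O)CC(=O)O | starting material
2 | (R)-2-(2,2-dimethyl-5-oxo-1,3-dioxolan-4-yl)acetic acid | CC1(C)OC(=O)[C@H](O1)CC(=O)O | intermediate
3 | (R)-2-(2,2-dimethyl-5-oxo-1,3-dioxolan-4-yl)acetyl chloride | CC1(C)OC(=O)[C@H](O1)CC(=O)Cl | intermediate
4 | (R)-2-(2,2-dimethyl-5-oxo-1,3-dioxolan-4-yl)-N-methoxy-N-methylacetamide | CC1(C)OC(=O)[C@H](O1)CC(=O)N(C)OC | intermediate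
5 | vinylmagnesium bromide | C=C[Mg]Br | starting material
6 | (5R)-6-ethenyl-5,6-dihydroxyocta-1,7-dien-3-one | C=CC(O)(C=C)[C@H](O)CC(=O)C=C | intermediate
7 | di-tert-butylsilyl bis(trifluoromethanesulfonate) | CC(C)(C)[Si](OS(=O)(=O)C(F)(F)F)(OS(=O)(=O)C(F)(F)F)C(C)(C)C | starting material
8 | 1-[(5R)-2,2-di-tert-butyl-4,4-diethenyl-1,3,2-dioxasilolan-5-yl]but-3-en-2-one | C=CC(O1)(C=C)[C@H](O[Si]1(C(C)(C)C)C(C)(C)C)CC(=O)C=C | intermediate
9 | cis-fused di-tert-butylsilylene of (4S,5R)-4,5-dihydroxy-4-vinylcyclohex-2-en-1-one | C1=C[C@@](O2)(C=C)[C@H](O[Si]2(C(C)(C)C)C(C)(C)C)CC1=O | intermediate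
10 | cis-fused di-tert-butylsilylene of (4S,5R)-4,5-dihydroxy-2-iodo-4-vinylcyclohex-2-en-1-one | IC1=C[C@@](O2)(C=C)[C@H](O[Si]2(C(C)(C)C)C(C)(C)C)CC1=O | intermediate
11 | (R)-4-benzyloxazolidin-2-one | O=C1N[C@H](Cc2ccccc2)CO1 | starting material
12 | hexanoyl chloride | CCCCCC(=O)Cl | starting material
13 | (R)-4-benzyl-3-hexanoyloxazolidin-2-one | CCCCCC(=O)N1[C@H](Cc2ccccc2)COC1=O | intermediate
14 | (R)-4-benzyl-3-[(R)-2-methylhexanoyl]oxazolidin-2-one | CCCC[C@@H](C)C(=O)N1[C@H](Cc2ccccc2)COC1=O | intermediate
15 | (R)-2-methylhexan-1-ol | CCCC[C@@H](C)CO | intermediate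
16 | (R)-2-methylhexanal | CCCC[C@@H](C)C=O | intermediate
17 | ethyl (R,E)-2,4-dimethyloct-2-enoate | CCCC[C@@H](C)/C=C(\C)C(=O)OCC | intermediate
18 | (R,E)-2,4-dimethyloct-2-enamide | CCCC[C@@H](C)/C=C(\C)C(N)=O | intermediate
19 | (R,E)-N-[(4S,5R)-4,5-(di-tert-butylsilanediyldioxy)-1-oxo-4-vinylcyclohex-2-en-2-yl]-2,4-dimethyloct-2-enamide | CCCC[C@@H](C)/C=C(\C)C(=O)NC1=C[C@@](O2)(C=C)[C@H](O[Si]2(C(C)(C)C)C(C)(C)C)CC1=O | intermediate
20 | (R,E)-N-[(4S,5R)-4,5-(di-tert-butylsilanediyldioxy)-1-oxo-4-[(E)-3-oxoprop-1-enyl]cyclohex-2-en-2-yl]-2,4-dimethyloct-2-enamide | CCCC[C@@H](C)/C=C(\C)C(=O)NC1=C[C@@](O2)(/C=C/C=O)[C@H](O[Si]2(C(C)(C)C)C(C)(C)C)CC1=O | intermediate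
21 | cyclopentane-1,3-dione | O=C1CCC(=O)C1 | starting material
22 | 3-hydroxy-2-nitrocyclopent-2-en-1-one | O=C1CCC(O)=C1[N+](=O)[O-] | intermediate
23 | 2-amino-3-hydroxycyclopent-2-en-1-one hydrochloride | NC1=C(O)CCC1=O.Cl | intermediate
24 | triethyl (E)-4-phosphonocrotonate | CCOC(=O)/C=C/CP(=O)(OCC)OCC | starting material
25 | (E)-4-(diethoxyphosphoryl)but-2-enoic acid | OC(=O)/C=C/CP(=O)(OCC)OCC | intermediate
26 | (E)-4-(diethoxyphosphoryl)but-2-enoyl chloride | ClC(=O)/C=C/CP(=O)(OCC)OCC | intermediate
27 | diethyl (E)-[4-[(2-hydroxy-5-oxocyclopent-1-en-1-yl)amino]-4-oxobut-2-en-1-yl]phosphonate | CCOP(=O)(OCC)C/C=C/C(=O)NC1=C(O)CCC1=O | intermediate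
28 | O4,O5-di-tert-butylsilanediyl derivative of the target | CCCC[C@@H](C)/C=C(\C)C(=O)NC1=C[C@@](O2)(/C=C/C=C/C=C/C(=O)NC3=C(O)CCC3=O)[C@H](O[Si]2(C(C)(C)C)C(C)(C)C)CC1=O | intermediate
29 | CNP0154433.2 | CCCC[C@@H](C)/C=C(\C)C(=O)NC1=C[C@@](O)(/C=C/C=C/C=C/C(=O)NC2=C(O)CCC2=O)[C@H](O)CC1=O | target

**Step count**

Total: 19 steps (10 in the main line, 5 for amide 18, 4 for phosphonate 27).
Longest linear sequence: 10 steps, from 1 through steps 1–6, 12, 13, 18 and 19.

**Steps most likely to fail**

1. Step 5 (key ring closure). The ruthenium carbene may load slowly on vinyl groups next to the fully substituted C4, so that the electron-poor acryloyl terminus couples between molecules or the catalyst decays before the ring closes. Fallback, setting out from 8: Luche reduction (NaBH4, CeCl3·7H2O, MeOH, −40 °C) should give the allylic alcohol 1-[(5R)-2,2-di-tert-butyl-4,4-diethenyl-1,3,2-dioxasilolan-5-yl]but-3-en-2-ol F1 as a mixture of carbinol epimers. Ring-closing metathesis of this electron-rich triene (second-generation Grubbs catalyst, CH2Cl2, 40 °C), still steered by the dioxasilolane, should give the cis-fused silylene of (4S,5R)-4-vinylcyclohex-2-ene-1,4,5-triol F2, and oxidation of its allylic hydroxyl with MnO2 in CH2Cl2 comes back to the route at 9. The ring is thus closed at the carbinol oxidation level and the enone is made afterwards.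

2. Step 13 (cross-metathesis). The vinyl group on the quaternary C4 may fail to enter the catalytic cycle while crotonaldehyde self-metathesises and the catalyst is consumed. Fallback, setting out from 19: Lemieux–Johnson cleavage (OsO4 cat., NaIO4, 2,6-lutidine, dioxane/water) of the vinyl group, the only alkene in 19 that is neither trisubstituted nor conjugated to a carbonyl group, should give the C4 carbaldehyde F3. Wittig homologation with (triphenylphosphoranylidene)acetaldehyde in toluene at 60 °C comes back to the route at 20.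

3. Step 18 (olefination). The basic phosphonate dianion may transfer protons instead of adding, deprotonating the enamide N–H and the C6 methylene of 20, after which E1cB loss of the C5 silyloxy group would open the tether. Fallback, setting out from 20: Wittig homologation with (triphenylphosphoranylidene)acetaldehyde should give the (2E,4E)-dienal F4. Separately, heating 23 with Meldrum's acid and Et3N in MeCN should give the malonamic acid 3-[(2-hydroxy-5-oxocyclopent-1-en-1-yl)amino]-3-oxopropanoic acid F5. Knoevenagel–Doebner condensation of the dienal with this acid (pyridine, piperidine cat., 50 °C), with loss of CO2, comes back to the route at 28 under weakly basic conditions.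

**Further compounds**

F1 | step 5 | 1-[(5R)-2,2-di-tert-butyl-4,4-diethenyl-1,3,2-dioxasilolan-5-yl]but-3-en-2-ol (carbinol epimers) | C=CC(O1)(C=C)[C@H](O[Si]1(C(C)(C)C)C(C)(C)C)CC(O)C=C
F2 | step 5 | cis-fused di-tert-butylsilylene (O4,O5) of (4S,5R)-4-vinylcyclohex-2-ene-1,4,5-triol (carbinol epimers) | OC1C=C[C@@](O2)(C=C)[C@H](O[Si]2(C(C)(C)C)C(C)(C)C)C1
F3 | step 13 | C4 carbaldehyde: (R,E)-N-[4,5-(di-tert-butylsilanediyldioxy)-4-formyl-1-oxocyclohex-2-en-2-yl]-2,4-dimethyloct-2-enamide, configuration as in 19 | CCCC[C@@H](C)/C=C(\C)C(=O)NC1=C[C@@](O2)(C=O)[C@H](O[Si]2(C(C)(C)C)C(C)(C)C)CC1=O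
F4 | step 18 | (2E,4E)-dienal: (R,E)-N-[(4S,5R)-4,5-(di-tert-butylsilanediyldioxy)-1-oxo-4-[(1E,3E)-5-oxopenta-1,3-dienyl]cyclohex-2-en-2-yl]-2,4-dimethyloct-2-enamide | CCCC[C@@H](C)/C=C(\C)C(=O)NC1=C[C@@](O2)(/C=C/C=C/C=O)[C@H](O[Si]2(C(C)(C)C)C(C)(C)C)CC1=O
F5 | step 18 | 3-[(2-hydroxy-5-oxocyclopent-1-en-1-yl)amino]-3-oxopropanoic acid | OC(=O)CC(=O)NC1=C(O)CCC1=O
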